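**Assumptions**
- The target has no stereocenters, so there is no enantiomer issue. The chalcone E-geometry in compound 9 is lost on cyclization.
- Methyl 3,5-dihydroxy-4-methoxybenzoate (methyl 4-O-methylgallate) is taken as a commercial starting material.
- An aryl sulfate monoester is acid-labile, so the target is isolated as its ammonium or cesium salt. The free-acid SMILES below is the same species.

## Retrosynthetic overview
1. Target ← regioselective 4'-O-sulfation of hispidulin (11), the proposed new step; 11 ← hydrogenolysis of the 5,7-di-O-benzyl flavone 10.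
2. The pyranone ring is closed last among the ring-forming steps: I2/DMSO oxidative cyclization of 2'-hydroxychalcone 9, which comes from Claisen–Schmidt condensation of acetophenone 7 with 4-hydroxybenzaldehyde (8).
3. Ring A is built from methyl 4-O-methylgallate so that the OMe sits between two OBn groups. CO2Me is converted to OH (reduction, oxidation, Baeyer–Villiger), then ortho-acetylation gives 7. The only free ortho-OH is then the one remote from the OMe, which sets 6-OMe and avoids the wogonin-type 8-OMe isomer.

## Route

**Step 1**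
Reactants: 1 (methyl 3,5-dihydroxy-4-methoxybenzoate)
Product: 2 (methyl 3,5-bis(benzyloxy)-4-methoxybenzoate)
Conditions: BnBr (2.3 equiv), K2CO3, DMF, 60 °C
Reagents that add atoms: benzyl bromide, BrCc1ccccc1
Why: Williamson O-benzylation of both phenols; the ester is untouched.

**Step 2**
Reactants: 2
Product: 3 ([3,5-bis(benzyloxy)-4-methoxyphenyl]methanol)
Conditions: LiAlH4, THF, 0 °C
Reagents that add atoms: none
Why: Hydride reduction of the ester to the primary alcohol; the benzyl ethers survive.

**Step 3**
Reactants: 3
Product: 4 (3,5-bis(benzyloxy)-4-methoxybenzaldehyde)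
Conditions: Dess–Martin periodinane, NaHCO3, CH2Cl2, rt
Reagents that add atoms: none
Why: Mild oxidation of the benzylic alcohol to the aldehyde with no over-oxidation.

**Step 4**
Reactants: 4
Product: 5 (3,5-bis(benzyloxy)-4-methoxyphenyl formate)
Conditions: mCPBA, NaHCO3, CH2Cl2, 0 °C → rt
Reagents that add atoms: mCPBA, OOC(=O)c1cccc(Cl)c1 (supplies the inserted O)
Why: Baeyer–Villiger oxidation of an electron-rich benzaldehyde; aryl migration gives the aryl formate, as in the conversion of 3,4,5-trimethoxybenzaldehyde to the phenol.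

**Step 5**
Reactants: 5
Product: 6 (3,5-bis(benzyloxy)-4-methoxyphenol)
Conditions: K2CO3, MeOH, rt
Reagents that add atoms: none
Why: Methanolysis of the formate ester releases the free phenol.

**Step 6**
Reactants: 6
Product: 7 (1-[4,6-bis(benzyloxy)-2-hydroxy-5-methoxyphenyl]ethan-1-one)
Conditions: AcOH (3 equiv), BF3·OEt2 (3 equiv), 70 °C, 3 h
Reagents that add atoms: acetic acid, CC(=O)O (supplies the acetyl group)
Why: BF3-promoted ortho-acylation of the phenol; both ortho positions are equivalent, so only one regioisomer forms, with the acetyl flanked by OH and OBn.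

**Step 7**
Reactants: 7; 8 (4-hydroxybenzaldehyde)
Product: 9 ((E)-1-[4,6-bis(benzyloxy)-2-hydroxy-5-methoxyphenyl]-3-(4-hydroxyphenyl)prop-2-en-1-one)
Conditions: KOH (4 equiv), EtOH/H2O, rt, 48 h; then HCl(aq) to pH 3
Reagents that add atoms: none (8 is the coupling partner)
Why: Claisen–Schmidt aldol condensation; the extra base covers the chelated 2'-OH and the 4-OH of the aldehyde, and the E-enone forms by dehydration.

**Step 8**
Reactants: 9
Product: 10 (5,7-bis(benzyloxy)-4'-hydroxy-6-methoxyflavone)
Conditions: I2 (0.15 equiv), DMSO, 120 °C, 2–3 h; Na2S2O3 workup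
Reagents that add atoms: none
Why: Iodine-catalyzed oxa-Michael/oxidative aromatization of the 2'-hydroxychalcone. The only free ortho-OH is on the carbon remote from the OMe, which places 6-OMe correctly.

**Step 9**
Reactants: 10
Product: 11 (hispidulin, 5,7,4'-trihydroxy-6-methoxyflavone)
Conditions: H2 (1 atm), 10% Pd/C, THF/EtOH, rt, 3 h
Reagents that add atoms: none
Why: Hydrogenolysis of both aryl benzyl ethers; the chromone C2=C3 and the aryl OMe survive under these mild conditions.

**Step 10**
Reactants: 11
Product: 12 (hispidulin 4'-sulfate, target)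
Conditions: Cs2CO3 (2.0 equiv), DMF, 0 °C, 15 min; then Me3N·SO3 (1.05 equiv), 0 → 40 °C, 12 h; aq. NH4HCO3 quench; C18 chromatography
Reagents that add atoms: trimethylamine–sulfur trioxide, C[N+](C)(C)S(=O)(=O)[O-] (supplies SO3)
Why: Proposed new method: protecting-group-free, 4'-selective sulfation by charge control. Two equivalents of base deprotonate the acidic 7-OH and the 4'-OH but not the chelated 5-OH. The 7-O⁻ is strongly stabilized by the chromone C4=O, so it is the weaker nucleophile, while the less delocalized 4'-O⁻ attacks the electrophilic S(VI) of Me3N·SO3. Sulfate transfer is also reversible, so 7-sulfate (a good sulfuryl donor) can funnel to the thermodynamically favored 4'-sulfate. The closest known chemistry is SO3·amine sulfation of phenoxides, and the reversed-acidity site selectivity seen in dianion alkylation of polyphenols.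

## Compound list
1 | methyl 3,5-dihydroxy-4-methoxybenzoate | COC(=O)c1cc(O)c(OC)c(O)c1 | starting material
2 | methyl 3,5-bis(benzyloxy)-4-methoxybenzoate | COC(=O)c1cc(OCc2ccccc2)c(OC)c(OCc2ccccc2)c1 | intermediate
3 | [3,5-bis(benzyloxy)-4-methoxyphenyl]methanol | OCc1cc(OCc2ccccc2)c(OC)c(OCc2ccccc2)c1 | intermediate
4 | 3,5-bis(benzyloxy)-4-methoxybenzaldehyde | O=Cc1cc(OCc2ccccc2)c(OC)c(OCc2ccccc2)c1 | intermediate
5 | 3,5-bis(benzyloxy)-4-methoxyphenyl formate | O=COc1cc(OCc2ccccc2)c(OC)c(OCc2ccccc2)c1 | intermediate
6 | 3,5-bis(benzyloxy)-4-methoxyphenol | Oc1cc(OCc2ccccc2)c(OC)c(OCc2ccccc2)c1 | intermediate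
7 | 1-[4,6-bis(benzyloxy)-2-hydroxy-5-methoxyphenyl]ethan-1-one | CC(=O)c1c(O)cc(OCc2ccccc2)c(OC)c1OCc1ccccc1 | intermediate
8 | 4-hydroxybenzaldehyde | O=Cc1ccc(O)cc1 | starting material
9 | (E)-chalcone, 2'-OH, 4',6'-di-OBn, 5'-OMe, 4-OH | O=C(/C=C/c1ccc(O)cc1)c1c(OCc2ccccc2)c(OC)c(OCc2ccccc2)cc1O | intermediate
10 | 5,7-bis(benzyloxy)-4'-hydroxy-6-methoxyflavone | COc1c(OCc2ccccc2)cc2oc(-c3ccc(O)cc3)cc(=O)c2c1OCc1ccccc1 | intermediate
11 | hispidulin | COc1c(O)cc2oc(-c3ccc(O)cc3)cc(=O)c2c1O | intermediate
12 | hispidulin 4'-sulfate | COc1c(O)cc2oc(-c3ccc(OS(=O)(=O)O)cc3)cc(=O)c2c1O | target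

**Total steps:** 10
**Longest linear sequence:** 10 steps (1 → 12)

**Three steps most likely to fail**
1. **Step 10 (proposed new step).** The 7-O versus 4'-O selectivity may be poor, giving 7-sulfate or 4',7-disulfate.
 - Fallback (known chemistry): sulfate compound 10, which has a single free OH, with SO3·pyridine/Et3N in DMF. Then do the Pd/C hydrogenolysis, reversing the order of steps 9 and 10.
2. **Step 6.** BF3·OEt2 at 70 °C may partly cleave the benzyl ethers or give low conversion.
 - Fallback: make 7 from 2,4,6-trihydroxyacetophenone. Dibenzylate with BnBr/K2CO3 to give 2-hydroxy-4,6-bis(benzyloxy)acetophenone; then do an Elbs persulfate para-hydroxylation (K2S2O8, NaOH; then HCl) at C5; then selectively methylate the non-chelated 5-OH with MeI/K2CO3.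
3. **Step 8.** A free 4'-OH under I2/DMSO at 120 °C may lead to ring iodination or partial debenzylation.
 - Fallback: use the Baker–Venkataraman route. Acylate 7 with 4-acetoxybenzoyl chloride/pyridine, rearrange with KOtBu to the 1,3-diketone, and cyclodehydrate with p-TsOH in toluene to give 10.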